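**Assumptions.** The target has no stereocentre, so "single enantiomer" means the achiral compound as drawn. 2,3-Dimethoxyphenol and 2',6'-dihydroxy-4'-methoxyacetophenone are taken as catalogue chemicals. The route is a paper design built on standard precedent and has not been run.

## Retrosynthetic overview

1. Target ⇐ threefold O-debenzylation of the 5,2',5'-tri-O-benzyl flavone; benzyl masks every phenol that ends free, and the methyl ethers are in place from the start.
2. Ring C (the only ring built, and built last) ⇐ oxidative cyclisation of a 2'-hydroxychalcone (O1–C2 bond, then C2=C3).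
3. Key C–C bond (C2–C3 of the flavone) ⇐ intermolecular Claisen–Schmidt aldol condensation of the ring A methyl ketone with the ring B aldehyde.
4. Ring B aldehyde ⇐ bromination, then Br/Li exchange and DMF, on 1,4-bis(benzyloxy)-2,3-dimethoxybenzene ⇐ 2,3-dimethoxyhydroquinone ⇐ para-oxidation of 2,3-dimethoxyphenol.
5. Ring A ketone ⇐ mono-O-benzylation of 2',6'-dihydroxy-4'-methoxyacetophenone; rings A and B are bought as aromatics.

## Route

Step 1
Reactants: 1 2,3-dimethoxyphenol
Product: 2 2,3-dimethoxy-1,4-benzoquinone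
Conditions: (KSO3)2NO (2.2 equiv), aq. KH2PO4, H2O/acetone, 0 °C to rt, 2 h
Reagents that add atoms: potassium nitrosodisulfonate (KSO3)2NO, [K+].[K+].[O]N(S(=O)(=O)[O-])S(=O)(=O)[O-]
Why: Teuber oxidation, in which the nitrosodisulfonate radical abstracts the phenolic hydrogen and a second equivalent delivers oxygen to the unsubstituted para carbon, so the para-quinone forms in preference to the ortho-quinone.

Step 2
Reactants: 2 2,3-dimethoxy-1,4-benzoquinone
Product: 3 2,3-dimethoxybenzene-1,4-diol
Conditions: Na2S2O4 (aq., excess), EtOAc/H2O, rt, 15 min, N2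
Reagents that add atoms: none
Why: Dithionite reduction of a quinone to its hydroquinone is a fast two-electron, two-proton transfer that touches nothing else in the molecule.

Step 3
Reactants: 3 2,3-dimethoxybenzene-1,4-diol
Product: 4 1,4-bis(benzyloxy)-2,3-dimethoxybenzene
Conditions: BnBr (2.3 equiv), K2CO3 (3 equiv), degassed DMF, N2, rt to 50 °C, 12 h
Reagents that add atoms: benzyl bromide, BrCc1ccccc1
Why: Williamson ether synthesis on both phenoxides, run without oxygen so the electron-rich hydroquinone is not re-oxidised before it is capped.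

Step 4
Reactants: 4 1,4-bis(benzyloxy)-2,3-dimethoxybenzene
Product: 5 2,5-bis(benzyloxy)-1-bromo-3,4-dimethoxybenzene
Conditions: NBS (1.05 equiv), MeCN, 0 °C to rt, dark, 2 h
Reagents that add atoms: N-bromosuccinimide, O=C1CCC(=O)N1Br
Why: Electrophilic aromatic bromination; the two free ring positions are equivalent by symmetry, so there is no regiochemical question, and the first bromine slows a second substitution.

Step 5
Reactants: 5 2,5-bis(benzyloxy)-1-bromo-3,4-dimethoxybenzene
Product: 8 2,5-bis(benzyloxy)-3,4-dimethoxybenzaldehyde, via aryllithium 6 (not isolated), via lithium hemiaminal alkoxide 7 (not isolated)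
Conditions: n-BuLi (1.1 equiv), THF, −78 °C, 15 min; DMF (3 equiv), −78 to 0 °C; 1 M aq. HCl
Reagents that add atoms: N,N-dimethylformamide, CN(C)C=O
Why: Bromine–lithium exchange at −78 °C outruns deprotonation of the benzylic CH2 groups, and Bouveault-type formylation with DMF gives a stable tetrahedral adduct that releases the aldehyde only on acidic quench.

Step 6
Reactants: 9 1-(2,6-dihydroxy-4-methoxyphenyl)ethan-1-one (2',6'-dihydroxy-4'-methoxyacetophenone)
Product: 10 1-[2-(benzyloxy)-6-hydroxy-4-methoxyphenyl]ethan-1-one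
Conditions: BnBr (1.05 equiv), K2CO3 (1.2 equiv), acetone, reflux, 6 h
Reagents that add atoms: benzyl bromide, BrCc1ccccc1
Why: Williamson mono-alkylation; the two hydroxyls are equivalent by symmetry, and after the first benzylation the remaining one is locked in a strong hydrogen bond to the ketone and reacts far more slowly.

Step 7
Reactants: 10 1-[2-(benzyloxy)-6-hydroxy-4-methoxyphenyl]ethan-1-one; 8 2,5-bis(benzyloxy)-3,4-dimethoxybenzaldehyde
Product: 12 (E)-1-[2-(benzyloxy)-6-hydroxy-4-methoxyphenyl]-3-[2,5-bis(benzyloxy)-3,4-dimethoxyphenyl]prop-2-en-1-one, via aldol adduct 11 (not isolated)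
Conditions: KOH (50% aq., 10 equiv), EtOH/THF, rt, 48 h
Reagents that add atoms: none
Why: Claisen–Schmidt crossed aldol condensation, in which the methyl ketone enolate adds to the non-enolisable aldehyde and E1cB dehydration of the aldol gives the conjugated, thermodynamically preferred E-enone.

Step 8
Reactants: 12 (E)-1-[2-(benzyloxy)-6-hydroxy-4-methoxyphenyl]-3-[2,5-bis(benzyloxy)-3,4-dimethoxyphenyl]prop-2-en-1-one
Product: 14 5-(benzyloxy)-2-[2,5-bis(benzyloxy)-3,4-dimethoxyphenyl]-7-methoxy-4H-chromen-4-one, via flavanone 13 (not isolated)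
Conditions: I2 (10 mol%), DMSO, 120 °C, 3 h
Reagents that add atoms: none
Why: Iodine-catalysed oxidative cyclisation, in which 6-endo oxa-Michael addition of the free 2'-hydroxyl closes ring C and the flavanone is dehydrogenated in the same pot with DMSO as terminal oxidant, which also removes its transient stereocentre.

Step 9
Reactants: 14 5-(benzyloxy)-2-[2,5-bis(benzyloxy)-3,4-dimethoxyphenyl]-7-methoxy-4H-chromen-4-one
Product: 15 5-hydroxy-2-(2,5-dihydroxy-3,4-dimethoxyphenyl)-7-methoxy-4H-chromen-4-one (5,2',5'-trihydroxy-7,3',4'-trimethoxyflavone)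
Conditions: H2 (1 atm), 10% Pd/C, THF/MeOH (1:1), rt, 4–6 h; filter and concentrate under N2
Reagents that add atoms: none
Why: Catalytic hydrogenolysis cleaves the three benzyl aryl ethers, leaves the methyl ethers and the chromone C2=C3 bond (a vinylogous ester) alone at 1 atm and rt, and keeps the hydroquinone ring B under reducing conditions as it is unmasked.

## Compound list

1 | 2,3-dimethoxyphenol | COc1cccc(O)c1OC | starting material
2 | 2,3-dimethoxy-1,4-benzoquinone | COC1=C(OC)C(=O)C=CC1=O | intermediate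
3 | 2,3-dimethoxybenzene-1,4-diol | COc1c(O)ccc(O)c1OC | intermediate
4 | 1,4-bis(benzyloxy)-2,3-dimethoxybenzene | c1cc(OCc2ccccc2)c(OC)c(OC)c1OCc1ccccc1 | intermediate
5 | 2,5-bis(benzyloxy)-1-bromo-3,4-dimethoxybenzene | Brc1cc(OCc2ccccc2)c(OC)c(OC)c1OCc1ccccc1 | intermediate
6 | [2,5-bis(benzyloxy)-3,4-dimethoxyphenyl]lithium | [Li]c1cc(OCc2ccccc2)c(OC)c(OC)c1OCc1ccccc1 | intermediate (not isolated)
7 | lithium [2,5-bis(benzyloxy)-3,4-dimethoxyphenyl](dimethylamino)methanolate (racemic) | CN(C)C(O[Li])c1cc(OCc2ccccc2)c(OC)c(OC)c1OCc1ccccc1 | intermediate (not isolated)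
8 | 2,5-bis(benzyloxy)-3,4-dimethoxybenzaldehyde | O=Cc1cc(OCc2ccccc2)c(OC)c(OC)c1OCc1ccccc1 | intermediate
9 | 1-(2,6-dihydroxy-4-methoxyphenyl)ethan-1-one | CC(=O)c1c(O)cc(OC)cc1O | starting material
10 | 1-[2-(benzyloxy)-6-hydroxy-4-methoxyphenyl]ethan-1-one | CC(=O)c1c(O)cc(OC)cc1OCc1ccccc1 | intermediate
11 | 1-[2-(benzyloxy)-6-hydroxy-4-methoxyphenyl]-3-[2,5-bis(benzyloxy)-3,4-dimethoxyphenyl]-3-hydroxypropan-1-one (racemic) | COc1cc(O)c(C(=O)CC(O)c2cc(OCc3ccccc3)c(OC)c(OC)c2OCc2ccccc2)c(OCc2ccccc2)c1 | intermediate (not isolated)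
12 | (E)-1-[2-(benzyloxy)-6-hydroxy-4-methoxyphenyl]-3-[2,5-bis(benzyloxy)-3,4-dimethoxyphenyl]prop-2-en-1-one | COc1cc(O)c(C(=O)/C=C/c2cc(OCc3ccccc3)c(OC)c(OC)c2OCc2ccccc2)c(OCc2ccccc2)c1 | intermediate
13 | 5-(benzyloxy)-2-[2,5-bis(benzyloxy)-3,4-dimethoxyphenyl]-7-methoxychroman-4-one (racemic) | COc1cc2OC(c3cc(OCc4ccccc4)c(OC)c(OC)c3OCc3ccccc3)CC(=O)c2c(OCc2ccccc2)c1 | intermediate (not isolated)
14 | 5-(benzyloxy)-2-[2,5-bis(benzyloxy)-3,4-dimethoxyphenyl]-7-methoxy-4H-chromen-4-one | COc1cc(OCc2ccccc2)c2c(=O)cc(-c3cc(OCc4ccccc4)c(OC)c(OC)c3OCc3ccccc3)oc2c1 | intermediate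
15 | 5-hydroxy-2-(2,5-dihydroxy-3,4-dimethoxyphenyl)-7-methoxy-4H-chromen-4-one | COc1cc(O)c2c(=O)cc(-c3cc(O)c(OC)c(OC)c3O)oc2c1 | target

## Step count and risks

Total steps: 9. Longest linear sequence: 8 steps (steps 1, 2, 3, 4, 5, 7, 8, 9, from 2,3-dimethoxyphenol); the ring A branch adds step 6.

**Step 7 (crossed aldol).** The aldehyde is electron-rich and ortho-substituted, so addition may be slow or stall at an aldol/retro-aldol equilibrium. The fallback sets out from aldehyde 8 and forms the same C–C bond by intermolecular Claisen-type acylation. Pinnick oxidation (NaClO2, NaH2PO4, 2-methyl-2-butene, t-BuOH/H2O) gives 2,5-bis(benzyloxy)-3,4-dimethoxybenzoic acid F1. Oxalyl chloride with catalytic DMF in CH2Cl2 converts it into 2,5-bis(benzyloxy)-3,4-dimethoxybenzoyl chloride F2. This C-acylates the lithium dianion of ketone 10 (LiN(SiMe3)2, 3.5 equiv, THF, −78 °C to rt) to give 1-[2-(benzyloxy)-6-hydroxy-4-methoxyphenyl]-3-[2,5-bis(benzyloxy)-3,4-dimethoxyphenyl]propane-1,3-dione F3. Cyclodehydration with catalytic p-TsOH in toluene at 80 °C then gives flavone 14, where the fallback rejoins the route; chalcone 12 and step 8 are bypassed.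

**Step 8 (oxidative cyclisation).** HI formed in the pot can partly cleave the 5-benzyl ether or iodinate ring A; partly debenzylated flavone would still converge on 15 in step 9, but ring iodination would not. The fallback sets out from chalcone 12 and avoids iodine. The chalcone is isomerised with NaOAc in refluxing EtOH to flavanone 13, which is isolated. Dehydrogenation with DDQ (1.5 equiv) in refluxing 1,4-dioxane then rejoins the route at 14. This fallback makes no compound outside the list, F0.

**Step 5 (lithiation and formylation).** The aryllithium sits ortho to a benzyl ether and can undergo proton transfer from the benzylic CH2 followed by anionic rearrangement if it warms before the quench. The fallback sets out from 4, skips bromide 5 and uses no organometallic. Vilsmeier–Haack formylation (POCl3, DMF, 70 °C) of this tetra-alkoxybenzene gives [2,5-bis(benzyloxy)-3,4-dimethoxybenzylidene]dimethyliminium chloride F4. Hydrolysis with aq. NaOAc rejoins the route at aldehyde 8.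

## Further compounds

F1 | step 7 | 2,5-bis(benzyloxy)-3,4-dimethoxybenzoic acid | O=C(O)c1cc(OCc2ccccc2)c(OC)c(OC)c1OCc1ccccc1
F2 | step 7 | 2,5-bis(benzyloxy)-3,4-dimethoxybenzoyl chloride | O=C(Cl)c1cc(OCc2ccccc2)c(OC)c(OC)c1OCc1ccccc1
F3 | step 7 | 1-[2-(benzyloxy)-6-hydroxy-4-methoxyphenyl]-3-[2,5-bis(benzyloxy)-3,4-dimethoxyphenyl]propane-1,3-dione | COc1cc(O)c(C(=O)CC(=O)c2cc(OCc3ccccc3)c(OC)c(OC)c2OCc2ccccc2)c(OCc2ccccc2)c1
F0 | step 8 | none | none
F4 | step 5 | [2,5-bis(benzyloxy)-3,4-dimethoxybenzylidene]dimethyliminium chloride | C[N+](C)=Cc1cc(OCc2ccccc2)c(OC)c(OC)c1OCc1ccccc1.[Cl-]
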